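**Plan**

1. Retrosynthesis: the bond between C1 of ring A and the carbinol carbon is cut first, as an allylboration, because HO–C–C1–C2(=CH2) is a homoallylic alcohol; this leaves an achiral (cyclohexa-1,4-dienyl)methyl boronate. The ring A bond C2–C3 (methylidene-bearing carbon to ring CH2) is cut next, as the insertion of an allene into an allyl–palladium bond. In ring B the C–Br bond (SN2) and the side-chain C=C (Horner–Wadsworth–Emmons) are cut back to (S)-limonene.
2. Forward, ring A: isobutyraldehyde and propargyl alcohol give an allenyl aldehyde (propargyl Claisen), which is extended to a (Z)-allylic carbonate; palladium-catalysed ring closure with borylation gives boronate 8.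
3. Forward, ring B: (S)-limonene supplies the side-chain-bearing centre; epoxidation and trans-diaxial hydrolysis relay it to both oxygenated carbons; triflate displacement with inversion gives the equatorial bromide; ozonolysis, olefination and redox steps give enal 20.
4. Union: phosphoric-acid-catalysed allylboration of 20 with 8 forms the last C–C bond, sets C1 of ring A and the carbinol centre (anti from a chair transition state with ring-fixed olefin geometry, absolute sense from the catalyst) and unveils the exocyclic methylene; desilylation ends the route.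
5. Enabling feature: in ring A, C2 carries the exocyclic methylene and lies between stereocentre C1 and the C3H2–C4H=C5H unit, with quaternary C6 closing the ring. C2 is thus the central carbon of an allyl unit (an allene central carbon in the precursor), C3–C4=C5 is an allyl electrophile, and C6 has no hydrogen, which blocks β-hydride elimination and aromatisation.

Key step: step 5

Assumption: the (S)-enantiomer of the phosphoric acid is chosen for step 15 because the (R)-acid is known to direct allyl boronates to the Re face of aryl and alkenyl aldehydes, and the Si face of 20 is the one that must be attacked.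

**Route**

Step 1
Reactants: 1 isobutyraldehyde (2-methylpropanal); 2 propargyl alcohol (prop-2-yn-1-ol)
Product: 4 2,2-dimethylpenta-3,4-dienal, via propargyl enol ether 3 (not isolated)
Conditions: TsOH·H2O (cat.), hydroquinone (cat.), diisopropylbenzene, 140–150 °C, Dean–Stark
Reagents that add atoms: none
Why: Acid-catalysed acetalisation and loss of propargyl alcohol should give the propargyl enol ether, whose propargyl Claisen ([3,3]-sigmatropic) rearrangement installs the quaternary carbon and the terminal allene in one operation, with no stereocentre involved.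

Step 2
Reactants: 4 2,2-dimethylpenta-3,4-dienal
Product: 5 methyl (2Z)-4,4-dimethylhepta-2,5,6-trienoate
Conditions: (CF3CH2O)2P(O)CH2CO2Me, KN(SiMe3)2, 18-crown-6, THF, −78 °C
Reagents that add atoms: methyl bis(2,2,2-trifluoroethyl)phosphonoacetate, COC(=O)CP(=O)(OCC(F)(F)F)OCC(F)(F)F
Why: The Still–Gennari olefination (electron-poor phosphonate, dissociated potassium counter-ion) should give the (Z)-enoate under kinetic control, and the aldehyde has no α-hydrogen to lose.

Step 3
Reactants: 5 methyl (2Z)-4,4-dimethylhepta-2,5,6-trienoate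
Product: 6 (2Z)-4,4-dimethylhepta-2,5,6-trien-1-ol
Conditions: i-Bu2AlH (2.2 equiv), CH2Cl2, −78 °C; aq. potassium sodium tartrate
Reagents that add atoms: none
Why: 1,2-Reduction of the enoate with i-Bu2AlH at low temperature should leave the olefin geometry and the allene untouched.

Step 4
Reactants: 6 (2Z)-4,4-dimethylhepta-2,5,6-trien-1-ol
Product: 7 (2Z)-4,4-dimethylhepta-2,5,6-trien-1-yl methyl carbonate
Conditions: ClCO2Me, pyridine, CH2Cl2, 0 °C
Reagents that add atoms: methyl chloroformate, COC(Cl)=O
Why: O-Acylation turns the alcohol into an ionisable allylic carbonate that on ionisation also releases the methoxide needed later to activate the diboron reagent.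

Step 5
Reactants: 7 (2Z)-4,4-dimethylhepta-2,5,6-trien-1-yl methyl carbonate
Product: 8 2-[(3,3-dimethylcyclohexa-1,4-dien-1-yl)methyl]-4,4,5,5-tetramethyl-1,3,2-dioxaborolane
Conditions: Pd2(dba)3 (2.5 mol %), B2pin2 (1.2 equiv), DMSO, 50 °C, slow addition of 7
Reagents that add atoms: bis(pinacolato)diboron, CC1(C)OB(OC1(C)C)B1OC(C)(C)C(C)(C)O1
Why: Proposed new method: zerovalent palladium ionises the (Z)-allylic carbonate (loss of CO2) to an anti-configured allylpalladium methoxide in which the CH2 terminus (the future ring CH2, C3) and the allene lie cis on the former Z-olefin; migratory insertion of the terminal allene π-bond into the Pd–C3 bond then joins C3 to the sp-hybridised central allene carbon (the future C2) and leaves a new allylpalladium over CH2(exo)–C2–C1, which has no β-hydrogen (its only sp3 neighbour is quaternary C6) and therefore waits for methoxide-assisted transmetalation with B2pin2 and C–B reductive elimination at its primary terminus. The closest known reaction types are the palladium-catalysed carbocyclisation of allene-substituted allylic carboxylates (allyl-to-central-allene-carbon bond formation), the palladium-catalysed three-component couplings of organic halides or acyl chlorides, allenes and dimetal reagents that give 2-substituted allylmetals, and the Miyaura borylation of allylic acetates and carbonates; their merger in one catalytic cycle with an allylic electrophile as initiator is the new element. Ring A closes in a 6-exo sense with respect to the terminal allene double bond (attack on the digonal carbon, the terminal CH2 staying outside the ring), helped by the gem-dimethyl group. No stereocentre is created, but the ring fixes C6 trans to the CH2B group across C1=C2, the geometry that later enforces the anti relationship. The step needs cyclisation to outrun direct borylation of the first allyl complex (intramolecular insertion against a slow bimolecular transmetalation), bond formation at the central rather than the proximal allene carbon (the normal regiochemistry of allene carbopalladation), and boron delivery to the primary rather than the neopentylic allyl terminus (steric bias).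

Step 6
Reactants: 9 (S)-(−)-limonene
Product: 11 (1R,2R,4S)-1-methyl-4-(prop-1-en-2-yl)cyclohexane-1,2-diol, via epoxide mixture 10 (not isolated)
Conditions: mCPBA (1.0 equiv), NaHCO3, CH2Cl2, 0 °C; then 1% aq. H2SO4, THF, 0 °C to rt
Reagents that add atoms: mCPBA, OOC(=O)c1cccc(Cl)c1; water, O
Why: Prilezhaev epoxidation should take the more electron-rich trisubstituted ring olefin, and acid-catalysed hydrolysis opens both epoxide diastereomers trans-diaxially (Fürst–Plattner rule, water at the tertiary carbon of one and at the secondary carbon of the other), so that they converge on one diol in which both new centres are relayed from the purchased centre.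

Step 7
Reactants: 11 (1R,2R,4S)-1-methyl-4-(prop-1-en-2-yl)cyclohexane-1,2-diol
Product: 12 (1R,2R,5S)-2-hydroxy-2-methyl-5-(prop-1-en-2-yl)cyclohexyl acetate
Conditions: Ac2O (1.2 equiv), pyridine, DMAP (cat.), CH2Cl2, 0 °C
Reagents that add atoms: acetic anhydride, CC(=O)OC(C)=O
Why: Acylation should be selective for the secondary hydroxyl, the tertiary one being far less reactive.

Step 8
Reactants: 12 (1R,2R,5S)-2-hydroxy-2-methyl-5-(prop-1-en-2-yl)cyclohexyl acetate
Product: 13 (1R,2R,5S)-2-methyl-5-(prop-1-en-2-yl)-2-[(triethylsilyl)oxy]cyclohexyl acetate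
Conditions: Et3SiOTf, 2,6-lutidine, CH2Cl2, −78 to 0 °C
Reagents that add atoms: triethylsilyl trifluoromethanesulfonate, CC[Si](CC)(CC)OS(=O)(=O)C(F)(F)F
Why: The silyl triflate silylates the hindered tertiary alcohol, which later prevents epoxide closure onto the activated neighbouring carbon.

Step 9
Reactants: 13 (1R,2R,5S)-2-methyl-5-(prop-1-en-2-yl)-2-[(triethylsilyl)oxy]cyclohexyl acetate
Product: 14 (1R,2R,5S)-5-acetyl-2-methyl-2-[(triethylsilyl)oxy]cyclohexyl acetate
Conditions: O3, CH2Cl2/MeOH, −78 °C; then Me2S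
Reagents that add atoms: ozone, [O-][O+]=O
Why: Ozonolysis with reductive work-up cleaves the only olefin to the methyl ketone, whose α-centre keeps the equatorial, thermodynamically preferred configuration.

Step 10
Reactants: 14 (1R,2R,5S)-5-acetyl-2-methyl-2-[(triethylsilyl)oxy]cyclohexyl acetate
Product: 15 methyl (2E)-3-{(1S,3R,4R)-3-(acetyloxy)-4-methyl-4-[(triethylsilyl)oxy]cyclohexyl}but-2-enoate
Conditions: (MeO)2P(O)CH2CO2Me, NaH, THF, 0 to 65 °C
Reagents that add atoms: trimethyl phosphonoacetate, COC(=O)CP(=O)(OC)OC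
Why: The Horner–Wadsworth–Emmons olefination of the methyl ketone should favour the (E)-enoate because of the size difference between the ring and the methyl group, and it is run before the bromide is present so that no enolate can displace a γ-halide.

Step 11
Reactants: 15 methyl (2E)-3-{(1S,3R,4R)-3-(acetyloxy)-4-methyl-4-[(triethylsilyl)oxy]cyclohexyl}but-2-enoate
Product: 16 methyl (2E)-3-{(1S,3R,4R)-3-hydroxy-4-methyl-4-[(triethylsilyl)oxy]cyclohexyl}but-2-enoate
Conditions: K2CO3 (cat.), MeOH, rt
Reagents that add atoms: none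
Why: Methanolysis (transesterification) removes the acetate while the methyl enoate stays a methyl ester, and the trans-diaxial arrangement of the two oxygens precludes silyl migration.

Step 12
Reactants: 16 methyl (2E)-3-{(1S,3R,4R)-3-hydroxy-4-methyl-4-[(triethylsilyl)oxy]cyclohexyl}but-2-enoate
Product: 18 methyl (2E)-3-{(1S,3S,4R)-3-bromo-4-methyl-4-[(triethylsilyl)oxy]cyclohexyl}but-2-enoate, via triflate 17 (not isolated)
Conditions: Tf2O, 2,6-lutidine, CH2Cl2, −78 °C; then Bu4NBr, −78 to 0 °C
Reagents that add atoms: tetrabutylammonium bromide, CCCC[N+](CCCC)(CCCC)CCCC.[Br-]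
Why: Triflation followed by SN2 displacement with bromide inverts the axial carbinol centre, the nucleophile entering equatorially anti to the triflate, which should give the equatorial bromide cis to the silyloxy group.

Step 13
Reactants: 18 methyl (2E)-3-{(1S,3S,4R)-3-bromo-4-methyl-4-[(triethylsilyl)oxy]cyclohexyl}but-2-enoate
Product: 19 (2E)-3-{(1S,3S,4R)-3-bromo-4-methyl-4-[(triethylsilyl)oxy]cyclohexyl}but-2-en-1-ol
Conditions: i-Bu2AlH (2.2 equiv), CH2Cl2, −78 °C; aq. potassium sodium tartrate
Reagents that add atoms: none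
Why: 1,2-Reduction of the enoate with a Lewis-acidic, non-basic hydride should spare the equatorial secondary bromide and the silyl ether.

Step 14
Reactants: 19 (2E)-3-{(1S,3S,4R)-3-bromo-4-methyl-4-[(triethylsilyl)oxy]cyclohexyl}but-2-en-1-ol
Product: 20 (2E)-3-{(1S,3S,4R)-3-bromo-4-methyl-4-[(triethylsilyl)oxy]cyclohexyl}but-2-enal
Conditions: MnO2 (excess), CH2Cl2, rt
Reagents that add atoms: none
Why: Allylic oxidation with MnO2 is neutral and should give the (E)-enal without isomerisation or enolisation.

Step 15
Reactants: 8 2-[(3,3-dimethylcyclohexa-1,4-dien-1-yl)methyl]-4,4,5,5-tetramethyl-1,3,2-dioxaborolane; 20 (2E)-3-{(1S,3S,4R)-3-bromo-4-methyl-4-[(triethylsilyl)oxy]cyclohexyl}but-2-enal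
Product: 22 (1R,2E)-3-{(1S,3S,4R)-3-bromo-4-methyl-4-[(triethylsilyl)oxy]cyclohexyl}-1-[(1R)-2,2-dimethyl-6-methylidenecyclohex-3-en-1-yl]but-2-en-1-ol, via borate ester 21 (not isolated)
Conditions: (S)-TRIP [(S)-3,3'-bis(2,4,6-triisopropylphenyl)-1,1'-binaphthyl-2,2'-diyl hydrogen phosphate] (5 mol %), 4 Å molecular sieves, toluene, −30 °C to rt; then aq. NaHCO3
Reagents that add atoms: none
Why: Chiral phosphoric acid-catalysed allylboration through a closed chair (Zimmerman–Traxler) transition state: the ring of 8 holds C6 trans to the CH2B group, so C6 sits equatorial and the anti relationship between the hydroxyl and C6 should result (C1 of ring A), the catalyst shields the Re face of the aldehyde so that the carbinol centre forms with R configuration, and the allylic transposition unveils the exocyclic methylene.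

Step 16
Reactants: 22 (1R,2E)-3-{(1S,3S,4R)-3-bromo-4-methyl-4-[(triethylsilyl)oxy]cyclohexyl}-1-[(1R)-2,2-dimethyl-6-methylidenecyclohex-3-en-1-yl]but-2-en-1-ol
Product: 23 (1R,2S,4S)-2-bromo-4-{(2E,4R)-4-[(1R)-2,2-dimethyl-6-methylidenecyclohex-3-en-1-yl]-4-hydroxybut-2-en-2-yl}-1-methylcyclohexan-1-ol
Conditions: Bu4NF, AcOH, THF, 0 °C to rt
Reagents that add atoms: none
Why: Buffered fluoride desilylation frees the tertiary alcohol without acid that would isomerise the skipped diene, and the alkoxide cis to the equatorial bromide cannot close an epoxide.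

**Compound list**

1 | isobutyraldehyde (2-methylpropanal) | CC(C)C=O | starting material
2 | propargyl alcohol (prop-2-yn-1-ol) | C#CCO | starting material
3 | 2-methyl-1-(prop-2-yn-1-yloxy)prop-1-ene | CC(C)=COCC#C | intermediate
4 | 2,2-dimethylpenta-3,4-dienal | O=CC(C)(C)C=C=C | intermediate
5 | methyl (2Z)-4,4-dimethylhepta-2,5,6-trienoate | C=C=CC(C)(C)/C=C\C(=O)OC | intermediate
6 | (2Z)-4,4-dimethylhepta-2,5,6-trien-1-ol | C=C=CC(C)(C)/C=C\CO | intermediate
7 | (2Z)-4,4-dimethylhepta-2,5,6-trien-1-yl methyl carbonate | C=C=CC(C)(C)/C=C\COC(=O)OC | intermediate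
8 | 2-[(3,3-dimethylcyclohexa-1,4-dien-1-yl)methyl]-4,4,5,5-tetramethyl-1,3,2-dioxaborolane | CC1(C)C=CCC(CB2OC(C)(C)C(C)(C)O2)=C1 | intermediate
9 | (S)-(−)-limonene | C=C(C)[C@H]1CCC(C)=CC1 | starting material
10 | (4S)-1-methyl-4-(prop-1-en-2-yl)-7-oxabicyclo[4.1.0]heptane, both epoxide diastereomers | C=C(C)[C@H]1CCC2(C)OC2C1 | intermediate
11 | (1R,2R,4S)-1-methyl-4-(prop-1-en-2-yl)cyclohexane-1,2-diol | C=C(C)[C@H]1CC[C@@](C)(O)[C@H](O)C1 | intermediate
12 | (1R,2R,5S)-2-hydroxy-2-methyl-5-(prop-1-en-2-yl)cyclohexyl acetate | C=C(C)[C@H]1CC[C@@](C)(O)[C@H](OC(C)=O)C1 | intermediate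
13 | (1R,2R,5S)-2-methyl-5-(prop-1-en-2-yl)-2-[(triethylsilyl)oxy]cyclohexyl acetate | C=C(C)[C@H]1CC[C@@](C)(O[Si](CC)(CC)CC)[C@H](OC(C)=O)C1 | intermediate
14 | (1R,2R,5S)-5-acetyl-2-methyl-2-[(triethylsilyl)oxy]cyclohexyl acetate | CC(=O)[C@H]1CC[C@@](C)(O[Si](CC)(CC)CC)[C@H](OC(C)=O)C1 | intermediate
15 | methyl (2E)-3-{(1S,3R,4R)-3-(acetyloxy)-4-methyl-4-[(triethylsilyl)oxy]cyclohexyl}but-2-enoate | COC(=O)/C=C(\C)[C@H]1CC[C@@](C)(O[Si](CC)(CC)CC)[C@H](OC(C)=O)C1 | intermediate
16 | methyl (2E)-3-{(1S,3R,4R)-3-hydroxy-4-methyl-4-[(triethylsilyl)oxy]cyclohexyl}but-2-enoate | COC(=O)/C=C(\C)[C@H]1CC[C@@](C)(O[Si](CC)(CC)CC)[C@H](O)C1 | intermediate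
17 | methyl (2E)-3-{(1S,3R,4R)-4-methyl-4-[(triethylsilyl)oxy]-3-[(trifluoromethanesulfonyl)oxy]cyclohexyl}but-2-enoate | COC(=O)/C=C(\C)[C@H]1CC[C@@](C)(O[Si](CC)(CC)CC)[C@H](OS(=O)(=O)C(F)(F)F)C1 | intermediate
18 | methyl (2E)-3-{(1S,3S,4R)-3-bromo-4-methyl-4-[(triethylsilyl)oxy]cyclohexyl}but-2-enoate | COC(=O)/C=C(\C)[C@H]1CC[C@@](C)(O[Si](CC)(CC)CC)[C@@H](Br)C1 | intermediate
19 | (2E)-3-{(1S,3S,4R)-3-bromo-4-methyl-4-[(triethylsilyl)oxy]cyclohexyl}but-2-en-1-ol | OC/C=C(\C)[C@H]1CC[C@@](C)(O[Si](CC)(CC)CC)[C@@H](Br)C1 | intermediate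
20 | (2E)-3-{(1S,3S,4R)-3-bromo-4-methyl-4-[(triethylsilyl)oxy]cyclohexyl}but-2-enal | O=C/C=C(\C)[C@H]1CC[C@@](C)(O[Si](CC)(CC)CC)[C@@H](Br)C1 | intermediate
21 | pinacol borate ester of 22 (O–B(pin) on the carbinol oxygen) | C=C1CC=CC(C)(C)[C@@H]1[C@H](OB2OC(C)(C)C(C)(C)O2)/C=C(\C)[C@H]1CC[C@@](C)(O[Si](CC)(CC)CC)[C@@H](Br)C1 | intermediate
22 | (1R,2E)-3-{(1S,3S,4R)-3-bromo-4-methyl-4-[(triethylsilyl)oxy]cyclohexyl}-1-[(1R)-2,2-dimethyl-6-methylidenecyclohex-3-en-1-yl]but-2-en-1-ol | C=C1CC=CC(C)(C)[C@@H]1[C@H](O)/C=C(\C)[C@H]1CC[C@@](C)(O[Si](CC)(CC)CC)[C@@H](Br)C1 | intermediate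
23 | (1R,2S,4S)-2-bromo-4-{(2E,4R)-4-[(1R)-2,2-dimethyl-6-methylidenecyclohex-3-en-1-yl]-4-hydroxybut-2-en-2-yl}-1-methylcyclohexan-1-ol | C=C1CC=CC(C)(C)[C@@H]1[C@H](O)/C=C(\C)[C@H]1CC[C@@](C)(O)[C@@H](Br)C1 | target

**Step count**

Total: 16 steps. Longest linear sequence: 11 steps (9 to 23, steps 6–16). The ring A arm needs 5 steps to 8 and 7 steps to 23.

**Steps most likely to fail**

Step 5 (Proposed new method). What may go wrong: borylation of the first allylpalladium complex before the allene inserts, or allyl–allyl coupling of 8 with unreacted 7. The fallback uses known chemistry and closes ring A after the union, on the same bond. Alcohol 6 is acetylated (Ac2O, pyridine) to (2Z)-4,4-dimethylhepta-2,5,6-trien-1-yl acetate F1. Hydroboration of its allene at the terminal carbon with (−)-diisopinocampheylborane (from (+)-α-pinene) and equilibration at 25 °C should give the (E)-γ-substituted allylborane F2. This adds to enal 20 at −78 °C through a chair transition state (Brown allene hydroboration–allylboration, anti and reagent-controlled, so C1 and the carbinol centre are set here) to give the borinate F3 and, after NaBO3 work-up, the homoallylic alcohol F4. Silylation (Et3SiOTf, 2,6-lutidine) gives the bis-silyl ether F5. An intramolecular palladium-ene cyclisation (Pd(PPh3)4, toluene, 80 °C) then closes ring A to the bis-silyl ether of the target F6: the (Z)-allylic acetate is ionised, the vinyl group inserts into the allyl–palladium bond in the 6-exo mode, and β-hydride elimination gives the exocyclic methylene. Bu4NF removes both silyl groups and the route is rejoined at 23.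

Step 15. What may go wrong: poor facial selectivity, or slow addition because the reacting γ-carbon of 8 is neopentylic. The fallback replaces catalyst control by a stoichiometric chiral borane. Oxidation of 8 (NaBO3·4H2O, THF/H2O) gives (3,3-dimethylcyclohexa-1,4-dien-1-yl)methanol F7, and PPh3/CCl4 (Appel reaction) gives 1-(chloromethyl)-3,3-dimethylcyclohexa-1,4-diene F8. Magnesium in THF gives the allyl Grignard reagent F9, which with (−)-B-methoxydiisopinocampheylborane (from (+)-α-pinene) gives the B-allyldiisopinocampheylborane F10. Its addition to 20 at −78 °C (Brown allylboration, Si-face attack, anti through the chair) gives the borinate F11, and oxidative work-up rejoins the route at 22.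

Step 12. What may go wrong: E2 elimination of the axial triflate 17 toward the neighbouring ring CH2, or substitution with retention through participation of the antiperiplanar silyloxy oxygen. The fallback sets the C–Br centre by hydrogen-atom delivery instead of SN2. Dess–Martin oxidation of 16 gives the ketone F12. Sc(OTf)3-catalysed condensation with 1,2-bis(tert-butyldimethylsilyl)hydrazine gives the N-silylhydrazone F13, and CuBr2/Et3N in MeOH converts it into the geminal dibromide F14. Bu3SnH (1 equiv) with Et3B/air at −78 °C then removes one bromine; the tin hydride should approach the α-bromo radical on the axial trajectory anti to the axial silyloxy group, so the remaining bromine is equatorial, and the route is rejoined at 18.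

**Further compounds**

F1 | step 5 | (2Z)-4,4-dimethylhepta-2,5,6-trien-1-yl acetate | C=C=CC(C)(C)/C=C\COC(C)=O
F2 | step 5 | (2Z,5E)-7-(diisopinocampheylboranyl)-4,4-dimethylhepta-2,5-dien-1-yl acetate | CC(=O)OC/C=C\C(C)(C)/C=C/CB([C@@H]1C[C@@H]2C[C@H]([C@H]1C)C2(C)C)[C@@H]1C[C@@H]2C[C@H]([C@H]1C)C2(C)C
F3 | step 5 | diisopinocampheylborinate of F4 | C=C[C@@H]([C@H](OB([C@@H]2C[C@@H]3C[C@H]([C@H]2C)C3(C)C)[C@@H]2C[C@@H]3C[C@H]([C@H]2C)C3(C)C)/C=C(\C)[C@H]1CC[C@@](C)(O[Si](CC)(CC)CC)[C@@H](Br)C1)C(C)(C)/C=C\COC(C)=O
F4 | step 5 | (2Z,5R,6R,7E)-8-{(1S,3S,4R)-3-bromo-4-methyl-4-[(triethylsilyl)oxy]cyclohexyl}-5-ethenyl-6-hydroxy-4,4-dimethylnona-2,7-dien-1-yl acetate | C=C[C@@H]([C@H](O)/C=C(\C)[C@H]1CC[C@@](C)(O[Si](CC)(CC)CC)[C@@H](Br)C1)C(C)(C)/C=C\COC(C)=O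
F5 | step 5 | 6-O-triethylsilyl ether of F4 | C=C[C@@H]([C@H](O[Si](CC)(CC)CC)/C=C(\C)[C@H]1CC[C@@](C)(O[Si](CC)(CC)CC)[C@@H](Br)C1)C(C)(C)/C=C\COC(C)=O
F6 | step 5 | bis(triethylsilyl) ether of 23 | C=C1CC=CC(C)(C)[C@@H]1[C@H](O[Si](CC)(CC)CC)/C=C(\C)[C@H]1CC[C@@](C)(O[Si](CC)(CC)CC)[C@@H](Br)C1
F7 | step 15 | (3,3-dimethylcyclohexa-1,4-dien-1-yl)methanol | CC1(C)C=CCC(CO)=C1
F8 | step 15 | 1-(chloromethyl)-3,3-dimethylcyclohexa-1,4-diene | CC1(C)C=CCC(CCl)=C1
F9 | step 15 | [(3,3-dimethylcyclohexa-1,4-dien-1-yl)methyl]magnesium chloride | CC1(C)C=CCC(C[Mg]Cl)=C1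
F10 | step 15 | B-[(3,3-dimethylcyclohexa-1,4-dien-1-yl)methyl]diisopinocampheylborane | CC1(C)C=CCC(CB([C@@H]2C[C@@H]3C[C@H]([C@H]2C)C3(C)C)[C@@H]2C[C@@H]3C[C@H]([C@H]2C)C3(C)C)=C1
F11 | step 15 | diisopinocampheylborinate of 22 | C=C1CC=CC(C)(C)[C@@H]1[C@H](OB([C@@H]2C[C@@H]3C[C@H]([C@H]2C)C3(C)C)[C@@H]2C[C@@H]3C[C@H]([C@H]2C)C3(C)C)/C=C(\C)[C@H]1CC[C@@](C)(O[Si](CC)(CC)CC)[C@@H](Br)C1
F12 | step 12 | methyl (2E)-3-{(1S,4R)-4-methyl-3-oxo-4-[(triethylsilyl)oxy]cyclohexyl}but-2-enoate | COC(=O)/C=C(\C)[C@H]1CC[C@@](C)(O[Si](CC)(CC)CC)C(=O)C1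
F13 | step 12 | N-(tert-butyldimethylsilyl)hydrazone of F12 | COC(=O)/C=C(\C)[C@H]1CC[C@@](C)(O[Si](CC)(CC)CC)C(=NN[Si](C)(C)C(C)(C)C)C1
F14 | step 12 | methyl (2E)-3-{(1S,4R)-3,3-dibromo-4-methyl-4-[(triethylsilyl)oxy]cyclohexyl}but-2-enoate | COC(=O)/C=C(\C)[C@H]1CC[C@@](C)(O[Si](CC)(CC)CC)C(Br)(Br)C1
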